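(The earlier runs and the new flask are calculated with constants of no real substance; scatter was added.)

**One ratio?** A one-step world has one ratio of X to J, standing still from start to end. The noon run is not that world: X over J read 7.74 at 4.00 min and 1.66 at 40.0 min.

| setting | noon | dusk | flask |
|---|---|---|---|
| L | 0.12 M | 0.080 M | 0.12 M |
| D | 2 equiv | 2 equiv | 2.00 equiv |
| remark | the very flask that is asked about, followed so far | run made earlier |  |
| time |  |  | 6.0 h |

noon run (percent of the L charged)

| time / min | X / % | J / % | L / % |
|---|---|---|---|
| 4.00 | 17.8 | 2.3 | 70.0 |
| 10.0 | 33.0 | 8.7 | 44.4 |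
| 20.0 | 45.1 | 20.3 | 23.6 |
| 30.0 | 51.1 | 27.8 | 13.7 |
| 40.0 | 54.9 | 33.1 | 7.9 |

dusk run (percent of the L charged)

| time / h | X / % | J / % | L / % |
|---|---|---|---|
| 0.200 | 29.0 | 8.9 | 51.2 |
| 0.667 | 50.4 | 29.2 | 16.0 |
| 1.00 | 54.7 | 35.5 | 7.9 |
| 1.50 | 57.8 | 38.8 | 2.4 |
| 2.50 | 59.7 | 39.5 | 0.2 |

(each reading ± 0.3 percentage points)

- ratio of X to J at 50 s
- ratio of X to J at 6.0 h
- which of X and J there is more of at 6.0 h

**Early end.** At 4.00 min in the noon run, L, X and J summed to 9.9 percentage points short of the charge, more than the J found. So I took J to wait behind something unseen, growing at first as the square of time while X grew as time. X over J then scales inversely with time, and I scaled the first reading to 50 s, which gave 37.1. This number is soft, since that J reading was 2.3 % with a scatter of 0.3 points.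

**Late end.** I reached the late ratio by two ways. The first used the split, the fraction of consumed L that appears as X: 0.596 from the last noon reading. The dusk run, at the same L of 7.9 %, read X 54.7 % against noon's 54.9 %, so the split read alike at these two charges. If the remainder becomes J, the ratio is 1.48. The second way was the last dusk reading itself, 1.51.

**Which cheats?** The split calls J whatever is not X, yet that dusk reading summed 0.6 points short, against a scatter of 0.3 points per reading. A sum of several readings scatters wider than one reading, so this was a hint and no proof. I leaned to the direct value, itself a reading with its scatter.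

**The check.** The forecast gave 40 and 1.48, with X ahead, on the ground that “L splits directly”. The flask gave 38.7 at 50 s and 1.51 at 6.0 h, with X at 59.4 % and J at 39.4 %. J has a half-life of 130 h by the reaction to Q alone, long against 6.0 h, and Q stood at 1.15 %. So the remainder of the split as read, 0.404, belongs beside J and Q together, 40.6 %, and not beside J.

    L + D ⇌ G (K = 52.0 /M, k = 0.170 /M/min)
    G → J (k = 0.0880 /min)
    L + D → X (k = 0.240 /M/min)
    J → Q (k = 8.60 × 10⁻⁵ /min)

**Second flask.** With 0.500 equiv of D as limiting reagent, and one D per L, the split gave X 0.298 and J with Q 0.202 of the L charged. Computed, that flask held X 29.7 %, J 19.7 %, Q 0.551 % and L 50.0 %, with D at 0.00853 % of its own charge.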